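Ring A is closed last, across C3–C4, by alkylating the C18 ester enolate at C4 with a primary chloride at C3. This exploits that the quaternary C4 of ring A bears an oxidised carbon (C18) and adjoins the C5 methine. (R)-Carvone supplies ring B, C5 and, as its 2-propenyl group, C4, C18 and C19; two enolate alkylations add C20 and the C1–C3 arm at C10. One operation forms the C3–C4 bond, closes ring A trans-fused and sets C4 (C18 equatorial), because the enolate carbon must eclipse C5–H. The precursor is a monocyclic cyclohexenyl triflate with a methyl propanoate arm on C5 and a 3-chloropropyl arm on C10.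

Key step: step 6

Remark: labdane numbering is used for all ring compounds, and the target is read as (13E)-18-acetoxy-8α-hydroxylabd-13-en-15-oic acid of the normal series (4α-CH2OAc equatorial, 4β-CH3, 5α-H, 8α-OH, 9α-H, 10β-CH3).

Step 1
Reactants: 1 (R)-(−)-carvone
Product: 3 (5R,6S)-2,6-dimethyl-5-(prop-1-en-2-yl)cyclohex-2-en-1-one, via lithium dienolate 2 (not isolated)
Conditions: LiN(i-Pr)2, THF, −78 °C; MeI, −78 → −20 °C
Reagents that add atoms: iodomethane, CI
Why: Kinetic deprotonation at the α'-carbon (future C10) and enolate C-alkylation bring in C20; the methyl should enter mainly anti to the 2-propenyl group, but this centre becomes trigonal again in step 2, so its epimer ratio does not matter.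

Step 2
Reactants: 3 (5R,6S)-2,6-dimethyl-5-(prop-1-en-2-yl)cyclohex-2-en-1-one
Product: 5 6-(3-chloropropyl)-2,6-dimethyl-5-(prop-1-en-2-yl)cyclohex-2-en-1-one (chloropropyl trans and 6-methyl cis to the propenyl group), via lithium dienolate 4 (not isolated)
Conditions: LiN(i-Pr)2, THF, −78 °C; DMPU, ICH2CH2CH2Cl, −78 → 0 °C
Reagents that add atoms: 1-chloro-3-iodopropane, ClCCCI
Why: Enolate alkylation in which only the iodide end of the dihalide reacts; the electrophile approaches the trisubstituted enolate carbon anti to the adjacent 2-propenyl group, which sets quaternary C10 with the C1–C3 arm trans and C20 cis to C4.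

Step 3
Reactants: 5 6-(3-chloropropyl)-2,6-dimethyl-5-(prop-1-en-2-yl)cyclohex-2-en-1-one
Product: 7 6-(3-chloropropyl)-2,6-dimethyl-5-(prop-1-en-2-yl)cyclohex-1-en-1-yl trifluoromethanesulfonate, via lithium enolate 6 (not isolated)
Conditions: LiBH(s-Bu)3, THF, −78 °C; PhNTf2, −78 → 0 °C
Reagents that add atoms: N-phenylbis(trifluoromethanesulfonimide), O=S(=O)(N(c1ccccc1)S(=O)(=O)C(F)(F)F)C(F)(F)F
Why: Conjugate hydride reduction of the carbonyl-hindered enone gives the regiodefined C9 enolate, which is triflated on oxygen; this removes the enone with its acidic γ-hydrogens before the key step and installs the handle for the C9 side chain.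

Step 4
Reactants: 7 6-(3-chloropropyl)-2,6-dimethyl-5-(prop-1-en-2-yl)cyclohex-1-en-1-yl trifluoromethanesulfonate
Product: 9 6-(3-chloropropyl)-5-(1-hydroxypropan-2-yl)-2,6-dimethylcyclohex-1-en-1-yl trifluoromethanesulfonate (both epimers at C4), via B-alkyl-9-BBN adduct 8 (not isolated)
Conditions: 9-BBN, THF, 0 °C → rt; H2O2, aq. NaOAc, 0 °C → rt
Reagents that add atoms: hydrogen peroxide, OO
Why: Brown hydroboration–oxidation places boron and then oxygen on the terminal carbon (C18) of the 1,1-disubstituted alkene only, the tetrasubstituted electron-poor enol triflate alkene being inert to 9-BBN; the configuration at C4 is irrelevant because C4 is enolised in step 6.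

Step 5
Reactants: 9 6-(3-chloropropyl)-5-(1-hydroxypropan-2-yl)-2,6-dimethylcyclohex-1-en-1-yl trifluoromethanesulfonate
Product: 11 methyl 2-[2-(3-chloropropyl)-2,4-dimethyl-3-(trifluoromethanesulfonyloxy)cyclohex-3-en-1-yl]propanoate, via carboxylic acid 10 (not isolated)
Conditions: TEMPO (cat.), PhI(OAc)2, MeCN/H2O, rt; then Me3SiCHN2, MeOH/toluene, 0 °C
Reagents that add atoms: water, O; (trimethylsilyl)diazomethane, C[Si](C)(C)C=[N+]=[N-]
Why: Nitroxyl-catalysed oxidation takes the primary alcohol through the aldehyde hydrate to the acid without touching the triflate or the chloride, and diazoalkane esterification gives the methyl ester needed for enolate formation.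

Step 6
Reactants: 11 methyl 2-[2-(3-chloropropyl)-2,4-dimethyl-3-(trifluoromethanesulfonyloxy)cyclohex-3-en-1-yl]propanoate
Product: 13 methyl 4β,8,10β-trimethyl-9-(trifluoromethanesulfonyloxy)-5α-decal-8-ene-4α-carboxylate (trans-decalin), via lithium ester enolate 12 (not isolated)
Conditions: LiN(i-Pr)2, THF, −78 °C; DMPU, −78 °C → rt
Reagents that add atoms: none
Why: LiN(i-Pr)2 removes the only acidic hydrogen left in 11, the α-hydrogen of the propanoate arm at C4 (C10 is quaternary and the former enone is now an enol triflate), and the lithium ester enolate displaces the primary chloride at C3 in an intramolecular SN2 enolate alkylation, the closest known reaction type being the classical ring-forming alkylation of ester enolates. Ring A closes in the 6-exo-tet mode through a chair in which the C5–C4 and C10–C1 bonds are both equatorial on ring B, so the trans ring fusion carried by C5 (H α) and C10 (CH3 β) is kept. The one new stereocentre, quaternary C4, is controlled by allylic 1,3-strain from C5: the planar enolate carbon C18 with its two oxygen substituents must eclipse the small C5–H and cannot lie next to the C5–C10 bond and the axial C20 methyl, so C18 becomes equatorial (4α) and C19 axial (4β), as in the target. Both C4 epimers of 11 converge because C4 is trigonal in 12. The step needs C- rather than O-alkylation, which ring size secures (O-attack would require an eight-membered ring), and it needs the enolate to form only at C4, which the lack of any other acidic site secures.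

Step 7
Reactants: 13 methyl 4β,8,10β-trimethyl-9-(trifluoromethanesulfonyloxy)-5α-decal-8-ene-4α-carboxylate
Product: 14 4α-(hydroxymethyl)-4β,8,10β-trimethyl-5α-decal-8-en-9-yl trifluoromethanesulfonate
Conditions: i-Bu2AlH, CH2Cl2, −78 → 0 °C
Reagents that add atoms: none
Why: Hydride reduction of the neopentyl ester gives the primary alcohol C18–OH at a stage where nothing else is reducible, the enol triflate being inert to i-Bu2AlH at low temperature.

Step 8
Reactants: 14 4α-(hydroxymethyl)-4β,8,10β-trimethyl-5α-decal-8-en-9-yl trifluoromethanesulfonate; 15 2-methyl-2-vinyl-1,3-dioxolane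
Product: 17 13,13-(ethylenedioxy)-14,15-dinorlabd-8-en-18-ol, via B-alkyl-9-BBN reagent 16 (not isolated)
Conditions: 15, 9-BBN, THF, rt; then 14, Pd(dppf)Cl2 (cat.), AsPh3, aq. K3PO4, DMF, 60 °C
Reagents that add atoms: none
Why: B-alkyl Suzuki–Miyaura coupling, in which zerovalent palladium inserts into the C9–OTf bond and the primary alkylborane delivers C11–C13 with C16, gives the tetrasubstituted C8=C9 alkene; 2,6,6-trisubstituted cyclohexenyl triflates of this kind are known to couple.

Step 9
Reactants: 17 13,13-(ethylenedioxy)-14,15-dinorlabd-8-en-18-ol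
Product: 19 13,13-(ethylenedioxy)-14,15-dinorlabdane-8α,18-diol, via 8α-boryl 18-O-boryl intermediate 18 (not isolated)
Conditions: BH3·SMe2 (excess), THF, 0 → 40 °C; then MeOH, aq. NaOH, H2O2, 0 → 50 °C
Reagents that add atoms: hydrogen peroxide, OO
Why: Brown hydroboration–oxidation of the tetrasubstituted alkene: borane should add syn from the α-face, anti to the axial C20 methyl, with boron on the less hindered C8, and oxidation with retention then gives 8α-OH (8β-CH3) and 9α-H (side chain β), which sets both C8 and C9.

Step 10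
Reactants: 19 13,13-(ethylenedioxy)-14,15-dinorlabdane-8α,18-diol
Product: 20 18-acetoxy-13,13-(ethylenedioxy)-14,15-dinorlabdan-8α-ol
Conditions: Ac2O, pyridine, CH2Cl2, 0 °C → rt
Reagents that add atoms: acetic anhydride, CC(=O)OC(C)=O
Why: Acylation distinguishes the primary C18 hydroxyl from the hindered tertiary C8 hydroxyl, which does not react without a nucleophilic catalyst.

Step 11
Reactants: 20 18-acetoxy-13,13-(ethylenedioxy)-14,15-dinorlabdan-8α-ol
Product: 21 18-acetoxy-8α-hydroxy-14,15-dinorlabdan-13-one
Conditions: PPTS, acetone/H2O, 45 °C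
Reagents that add atoms: water, O
Why: Mild acid-catalysed acetal hydrolysis frees the C13 methyl ketone while the acetate and the acid-sensitive tertiary alcohol survive.

Step 12
Reactants: 21 18-acetoxy-8α-hydroxy-14,15-dinorlabdan-13-one
Product: 22 allyl (13E)-18-acetoxy-8α-hydroxylabd-13-en-15-oate
Conditions: (EtO)2P(O)CH2CO2CH2CH=CH2 (slight excess over NaH), NaH, THF, 0 → 50 °C
Reagents that add atoms: allyl diethylphosphonoacetate, C=CCOC(=O)CP(=O)(OCC)OCC
Why: Horner–Wadsworth–Emmons olefination of the methyl ketone should favour the (13E) enoate, with the ester anti to the larger C12 chain, and the minor (13Z) ester is removed by chromatography.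

Step 13
Reactants: 22 allyl (13E)-18-acetoxy-8α-hydroxylabd-13-en-15-oate
Product: 23 (13E)-18-acetoxy-8α-hydroxylabd-13-en-15-oic acid
Conditions: Pd(PPh3)4 (cat.), morpholine, THF, rt
Reagents that add atoms: none
Why: Tsuji–Trost-type deallylation, in which zerovalent palladium ionises the allyl ester and morpholine traps the allyl group, frees the acid under neutral conditions that leave the acetate, the tertiary alcohol and the alkene geometry untouched.

Compound list
1 | (R)-(−)-carvone, (5R)-2-methyl-5-(prop-1-en-2-yl)cyclohex-2-en-1-one | CC(=C)[C@@H]1CC=C(C)C(=O)C1 | starting material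
2 | lithium cross-conjugated dienolate of 1 (O–Li on C1, C1=C6) | CC(=C)[C@@H]1CC=C(C)C(O[Li])=C1 | intermediate
3 | (5R,6S)-2,6-dimethyl-5-(prop-1-en-2-yl)cyclohex-2-en-1-one (trans-6-methylcarvone, expected major epimer) | CC(=C)[C@@H]1CC=C(C)C(=O)[C@H]1C | intermediate
4 | lithium dienolate of 3 (O–Li on C1, C1=C6) | CC(=C)[C@@H]1CC=C(C)C(O[Li])=C1C | intermediate
5 | 6-(3-chloropropyl)-2,6-dimethyl-5-(prop-1-en-2-yl)cyclohex-2-en-1-one, carvone centre unchanged, chloropropyl trans and 6-methyl cis to the propenyl group | CC(=C)[C@@H]1CC=C(C)C(=O)[C@@]1(C)CCCCl | intermediate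
6 | lithium enolate from conjugate reduction of 5 (O–Li on C1, C1=C2) | CC(=C)[C@@H]1CCC(C)=C(O[Li])[C@@]1(C)CCCCl | intermediate
7 | 6-(3-chloropropyl)-2,6-dimethyl-5-(prop-1-en-2-yl)cyclohex-1-en-1-yl trifluoromethanesulfonate (ring centres as in 5) | CC(=C)[C@@H]1CCC(C)=C(OS(=O)(=O)C(F)(F)F)[C@@]1(C)CCCCl | intermediate
8 | adduct of 7 with 9-BBN, boron on the former =CH2 carbon (C18), both C4 epimers | CC(CB2C3CCCC2CCC3)[C@@H]1CCC(C)=C(OS(=O)(=O)C(F)(F)F)[C@@]1(C)CCCCl | intermediate
9 | 6-(3-chloropropyl)-5-(1-hydroxypropan-2-yl)-2,6-dimethylcyclohex-1-en-1-yl trifluoromethanesulfonate, both C4 epimers | CC(CO)[C@@H]1CCC(C)=C(OS(=O)(=O)C(F)(F)F)[C@@]1(C)CCCCl | intermediate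
10 | 2-[2-(3-chloropropyl)-2,4-dimethyl-3-(trifluoromethanesulfonyloxy)cyclohex-3-en-1-yl]propanoic acid, both C4 epimers | CC(C(=O)O)[C@@H]1CCC(C)=C(OS(=O)(=O)C(F)(F)F)[C@@]1(C)CCCCl | intermediate
11 | methyl ester of 10 | COC(=O)C(C)[C@@H]1CCC(C)=C(OS(=O)(=O)C(F)(F)F)[C@@]1(C)CCCCl | intermediate
12 | lithium ester enolate of 11 (C4 trigonal) | COC(O[Li])=C(C)[C@@H]1CCC(C)=C(OS(=O)(=O)C(F)(F)F)[C@@]1(C)CCCCl | intermediate
13 | methyl 4β,8,10β-trimethyl-9-(trifluoromethanesulfonyloxy)-5α-decal-8-ene-4α-carboxylate (trans-decalin, C18 ester equatorial) | COC(=O)[C@]1(C)CCC[C@]2(C)C(OS(=O)(=O)C(F)(F)F)=C(C)CC[C@@H]12 | intermediate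
14 | 4α-(hydroxymethyl)-4β,8,10β-trimethyl-5α-decal-8-en-9-yl trifluoromethanesulfonate | OC[C@]1(C)CCC[C@]2(C)C(OS(=O)(=O)C(F)(F)F)=C(C)CC[C@@H]12 | intermediate
15 | 2-methyl-2-vinyl-1,3-dioxolane | C=CC1(C)OCCO1 | starting material
16 | 9-[2-(2-methyl-1,3-dioxolan-2-yl)ethyl]-9-borabicyclo[3.3.1]nonane | CC1(CCB2C3CCCC2CCC3)OCCO1 | intermediate
17 | 13,13-(ethylenedioxy)-14,15-dinorlabd-8-en-18-ol (C8=C9 alkene) | OC[C@]1(C)CCC[C@]2(C)C(CCC3(C)OCCO3)=C(C)CC[C@@H]12 | intermediate
18 | 8α-boryl 18-O-boryl derivative of 17 after syn addition of B–H (9α-H) | BOC[C@]1(C)CCC[C@]2(C)[C@@H](CCC3(C)OCCO3)[C@](C)(B)CC[C@@H]12 | intermediate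
19 | 13,13-(ethylenedioxy)-14,15-dinorlabdane-8α,18-diol | OC[C@]1(C)CCC[C@]2(C)[C@@H](CCC3(C)OCCO3)[C@](C)(O)CC[C@@H]12 | intermediate
20 | 18-acetoxy-13,13-(ethylenedioxy)-14,15-dinorlabdan-8α-ol | CC(=O)OC[C@]1(C)CCC[C@]2(C)[C@@H](CCC3(C)OCCO3)[C@](C)(O)CC[C@@H]12 | intermediate
21 | 18-acetoxy-8α-hydroxy-14,15-dinorlabdan-13-one | CC(=O)OC[C@]1(C)CCC[C@]2(C)[C@@H](CCC(C)=O)[C@](C)(O)CC[C@@H]12 | intermediate
22 | allyl (13E)-18-acetoxy-8α-hydroxylabd-13-en-15-oate | CC(=O)OC[C@]1(C)CCC[C@]2(C)[C@@H](CC/C(C)=C/C(=O)OCC=C)[C@](C)(O)CC[C@@H]12 | intermediate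
23 | (13E)-18-acetoxy-8α-hydroxylabd-13-en-15-oic acid | CC(=O)OC[C@]1(C)CCC[C@]2(C)[C@@H](CC/C(C)=C/C(=O)O)[C@](C)(O)CC[C@@H]12 | target

Total step count: 13. Longest linear sequence: 13 steps from 1 (15 enters in step 8 after hydroboration in the same flask).

Steps most likely to fail

Step 6. The SN2 closure at the primary chloride may be slow for the hindered, fully substituted lithium enolate, so that proton exchange or intermolecular Claisen condensation take over. The fallback sets out from acid 10, isolated after the oxidation stage of step 5 instead of being esterified. LiN(i-Pr)2 (2.2 equiv) in THF/DMPU at 0 °C → rt would give the dilithium enediolate F1, a much stronger nucleophile that cannot self-condense. Under the same allylic-strain control it should close the ring to the bicyclic 4α-carboxylic acid F2, and Me3SiCHN2 in MeOH then returns to the route at 13.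

Step 9. Addition of borane to the tetrasubstituted C8=C9 bond may be sluggish or misdirected, and boron may migrate toward C17 on heating. The fallback sets out from 17. m-CPBA with NaHCO3 in CH2Cl2 would give the 8α,9α-epoxide F3 by attack anti to C20. Cp2TiCl2 with Mn (which forms Cp2TiCl, trivalent titanium) and water as hydrogen-atom source in THF would then open the more congested C9–O bond homolytically and reduce the C9 radical from the α-face, returning to the route at 19.

Step 2. C-alkylation of the hindered trisubstituted enolate carbon by an unactivated primary iodide may be slow, with O-alkylation and enolate equilibration competing. The fallback sets out from 3. Its enolate 4 would be alkylated with allyl bromide, a far better electrophile, to give 6-allyl-6-methylcarvone F4 with the same facial preference. Hydroboration with catecholborane catalysed by RhCl(PPh3)3, selective for the monosubstituted alkene over the 1,1-disubstituted alkene and the ketone, would give the catechol boronate F5. Oxidation with H2O2 at pH 7 would give the primary alcohol F6, and PPh3/CCl4 (Appel reaction) returns to the route at 5.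

Further compounds
F1 | step 6 | dilithium enediolate of acid 10 | [Li]OC(O[Li])=C(C)[C@@H]1CCC(C)=C(OS(=O)(=O)C(F)(F)F)[C@@]1(C)CCCCl
F2 | step 6 | 4β,8,10β-trimethyl-9-(trifluoromethanesulfonyloxy)-5α-decal-8-ene-4α-carboxylic acid | OC(=O)[C@]1(C)CCC[C@]2(C)C(OS(=O)(=O)C(F)(F)F)=C(C)CC[C@@H]12
F3 | step 9 | 8α,9α-epoxy-13,13-(ethylenedioxy)-14,15-dinorlabdan-18-ol | OC[C@]1(C)CCC[C@]2(C)[C@]3(CCC4(C)OCCO4)O[C@]3(C)CC[C@@H]12
F4 | step 2 | 6-allyl-2,6-dimethyl-5-(prop-1-en-2-yl)cyclohex-2-en-1-one, allyl trans to the propenyl group | CC(=C)[C@@H]1CC=C(C)C(=O)[C@@]1(C)CC=C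
F5 | step 2 | 2-(3-substituted propyl)-1,3,2-benzodioxaborole from F4 (boron on the terminal carbon of the former allyl group) | CC(=C)[C@@H]1CC=C(C)C(=O)[C@@]1(C)CCCB2Oc3ccccc3O2
F6 | step 2 | 6-(3-hydroxypropyl)-2,6-dimethyl-5-(prop-1-en-2-yl)cyclohex-2-en-1-one | CC(=C)[C@@H]1CC=C(C)C(=O)[C@@]1(C)CCCO
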